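The six-membered carbocycle, ring A (bridgehead CH, CH=CH, the carbon of the exocyclic enol ether, the quaternary ring-fusion carbon, CH2), is not assembled as such. An intramolecular Diels–Alder reaction of a lactone-fused cyclopentadiene first gives the easier tetracyclic norbornene with five of the six stereocentres. Dibromocarbene addition to its trisubstituted C=C and electrocyclic opening of the cyclopropane then insert one CH between the two alkene carbons: the five-membered ring becomes ring A, and loss of HBr creates the C=C–C=CH–O dienol-lactone unit of rings A and D in the same operation. The precursor is thus a norbornene allylic lactone that contains neither ring A nor the enol ether.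

Key step: step 8

Remark: ring A = cyclohexadiene, ring B = cyclopentane with CH3/CO2Me, ring C = second cyclopentane, ring D = pyran; cyclopentadienes 13, 15 and 16 are drawn as the one 1,5-hydrogen-shift isomer that can cyclise, 10 is a mixture of epimers at the ring carbon (removed in step 5) and 23 a mixture of anomers (settled in step 11).

Step 1
Reactants: 1 methyl (2R)-oxirane-2-carboxylate; 2 allylmagnesium bromide
Product: 3 methyl (2R)-2-hydroxyhex-5-enoate
Conditions: CH2=CHCH2MgBr (1.1 equiv), CuI (10 mol%), THF, −78 °C; aq. NH4Cl
Reagents that add atoms: allylmagnesium bromide 2, C=CC[Mg]Br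
Why: Copper-catalysed SN2 opening of the glycidate at its unsubstituted CH2 should outrun addition to the ester at −78 °C and leaves the stereocentre untouched, so 3 keeps the R configuration of 1.

Step 2
Reactants: 3 methyl (2R)-2-hydroxyhex-5-enoate; 4 methyl methacrylate
Product: 5 dimethyl (2R,5E)-2-hydroxy-6-methylhept-5-enedioate
Conditions: 4 (10 equiv), (H2IMes)(PCy3)Cl2Ru=CHPh (second-generation Grubbs catalyst, 5 mol%), CH2Cl2, 40 °C
Reagents that add atoms: methyl methacrylate 4, C=C(C)C(=O)OC
Why: Cross-metathesis of the terminal alkene with excess methacrylate should give the trisubstituted enoate with the favoured E geometry (ester trans to the chain), which later places CO2Me endo and CH3 exo.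

Step 3
Reactants: 5 dimethyl (2R,5E)-2-hydroxy-6-methylhept-5-enedioate; 6 trifluoromethanesulfonic anhydride
Product: 7 dimethyl (2R,5E)-6-methyl-2-(trifluoromethanesulfonyloxy)hept-5-enedioate
Conditions: Tf2O, 2,6-lutidine, CH2Cl2, −78 °C
Reagents that add atoms: trifluoromethanesulfonic anhydride 6, O=S(=O)(OS(=O)(=O)C(F)(F)F)C(F)(F)F
Why: O-Sulfonylation with retention turns the secondary alcohol into an alpha-triflyloxy ester, a very reactive SN2 electrophile.

Step 4
Reactants: 7 dimethyl (2R,5E)-6-methyl-2-(trifluoromethanesulfonyloxy)hept-5-enedioate; 8 cyclopent-2-en-1-one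
Product: 10 dimethyl (2R,5E)-6-methyl-2-(2-oxocyclopent-3-en-1-yl)hept-5-enedioate, via cyclopentenone lithium enolate 9 (not isolated)
Conditions: 8, LiN(i-Pr)2, THF, −78 °C; then 7, −78 to −30 °C
Reagents that add atoms: cyclopent-2-en-1-one 8, O=C1C=CCC1
Why: The kinetic alpha'-enolate of cyclopentenone should displace the triflate by SN2 with inversion (enolate alkylation with a 2-triflyloxy ester), which sets the side-chain stereocentre that controls all later ones; the descriptor stays R only because the priorities change.

Step 5
Reactants: 10 dimethyl (2R,5E)-6-methyl-2-(2-oxocyclopent-3-en-1-yl)hept-5-enedioate; 11 N-phenylbis(trifluoromethanesulfonimide)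
Product: 13 dimethyl (2R,5E)-6-methyl-2-[2-(trifluoromethanesulfonyloxy)cyclopenta-1,3-dien-1-yl]hept-5-enedioate, via potassium dienolate 12 (not isolated)
Conditions: KN(SiMe3)2, THF, −78 °C; then PhNTf2, −78 to 0 °C
Reagents that add atoms: N-phenylbis(trifluoromethanesulfonimide) 11, O=S(=O)(N(c1ccccc1)S(=O)(=O)C(F)(F)F)C(F)(F)F
Why: Deprotonation at the only alpha-CH of the ketone (more acidic than the ester alpha-CH, so the stereocentre is kept) gives the cross-conjugated dienolate, and O-triflation gives the cyclopentadienyl triflate with the leaving group next to the side-chain carbon.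

Step 6
Reactants: 13 dimethyl (2R,5E)-6-methyl-2-[2-(trifluoromethanesulfonyloxy)cyclopenta-1,3-dien-1-yl]hept-5-enedioate; 14 (tributylstannyl)methanol
Product: 16 methyl (2E)-2-methyl-5-[(4R)-3-oxo-1,3,4,5-tetrahydrocyclopenta[c]pyran-4-yl]pent-2-enoate, via hydroxymethyl diene 15 (not isolated)
Conditions: Bu3SnCH2OH, Pd(PPh3)4 (5 mol%), LiCl, dioxane, 60 °C; then TsOH (cat.), CH2Cl2, 20 °C
Reagents that add atoms: (tributylstannyl)methanol 14, CCCC[Sn](CCCC)(CCCC)CO
Why: Stille hydroxymethylation puts the CH2OH carbon on the diene carbon next to the side chain, and acid-catalysed closure of the six-membered lactone ties the stereocentre into a ring before the much slower cycloaddition can start; base is avoided because an (acyloxymethyl)cyclopentadiene eliminates to a fulvene.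

Step 7
Reactants: 16 methyl (2E)-2-methyl-5-[(4R)-3-oxo-1,3,4,5-tetrahydrocyclopenta[c]pyran-4-yl]pent-2-enoate
Product: 17 tetracyclic norbornene lactone (norbornene whose alkene carbon next to the quaternary bridgehead carries the CH2–O of the cis-fused delta-lactone ring D; ring C exo-fused; CO2Me endo and CH3 exo on the quaternary carbon of ring B)
Conditions: toluene (0.01 M), BHT, 140 °C, sealed tube
Reagents that add atoms: none
Why: In this intramolecular Diels–Alder reaction the three-atom tether on the diene terminus can reach only the diene face on which the pseudo-axial side chain of the lactone stereocentre lies and must fuse ring C exo, while the E-enoate puts CO2Me endo and CH3 exo, so one stereocentre should set the quaternary ring-fusion carbon, both neighbouring CH centres and the quaternary ester carbon.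

Step 8
Reactants: 17 tetracyclic norbornene lactone; 18 phenyl(tribromomethyl)mercury
Product: 21 2-bromo-1,3-diene enol lactone (bicyclo[3.2.1]octadiene with Br on the middle carbon of the three-carbon bridge), via exo-dibromocyclopropane 19 (not isolated), via allylic dibromide 20 (not isolated)
Conditions: PhHgCBr3 (1.5 equiv), benzene, 80 °C; then DBU, 80 °C
Reagents that add atoms: phenyl(tribromomethyl)mercury 18, BrC(Br)(Br)[Hg]c1ccccc1
Why: Dibromocarbene, set free thermally under neutral conditions so that lactone and ester survive, adds to the strained trisubstituted norbornene C=C from the exo face (syn to the CH2 bridge) and closes the cyclopropane of 19 in a concerted [2+1] cheletropic step. The bromine that points to the CH2 bridge then leaves with disrotatory two-electron electrocyclic opening, which cleaves the former alkene sigma bond, so the five-membered ring becomes six-membered ring A by ring expansion and the allyl cation/bromide pair collapses to the exo allylic bromide 20. DBU removes HBr in the 1,4 sense from the O–CH2 group, the only possible direction because the other neighbour of the allyl unit is a bridgehead, which gives the diene conjugated with the enol lactone of ring D. The closest known reaction type is the dihalocarbene ring expansion of norbornene to 3,4-dihalobicyclo[3.2.1]oct-2-ene. No stereocentre of 21 is created, since the two cyclopropane centres of 19 and the CHBr centre of 20 end sp2, and the five stereocentres of 17 are not touched. The step needs exo-face attack and reaction at one alkene only, which the norbornene geometry and the absence of any other C=C bond secure.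

Step 9
Reactants: 21 2-bromo-1,3-diene enol lactone
Product: 22 dienol lactone (ring A CH=CH–C(=CH–O), ring D enol delta-lactone)
Conditions: Pd(OAc)2 (5 mol%), PPh3, HCO2H, Et3N, DMF, 60 °C
Reagents that add atoms: none
Why: Palladium-catalysed formate reduction of the vinyl bromide (oxidative addition, formate to hydride, reductive elimination) should replace Br by H without touching diene, enol lactone or ester, and no stereocentre is involved.

Step 10
Reactants: 22 dienol lactone
Product: 23 lactol (2-hydroxy-2H-pyran ring D, mixture of anomers)
Conditions: i-Bu2AlH (1.1 equiv), CH2Cl2, −78 °C; aq. potassium sodium tartrate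
Reagents that add atoms: none
Why: At −78 °C the electrophilic enol lactone should be reduced to the lactol, held as the aluminium hemiacetal until work-up, in preference to the hindered methyl ester on the quaternary carbon; the new acetal centre is free to anomerise afterwards.

Step 11
Reactants: 23 lactol; 24 3-methylbutanoic anhydride
Product: 25 target CNP0315847.1
Conditions: (Me2CHCH2CO)2O, Et3N, DMAP (cat.), CH2Cl2, 0 °C
Reagents that add atoms: 3-methylbutanoic anhydride 24, CC(C)CC(=O)OC(=O)CC(C)C
Why: DMAP-catalysed acylation of the equilibrating lactol should trap the anomer with the hydroxyl on the convex face (cis to the hydrogen and trans to the ring-C carbon at the neighbouring centre), which is both the less strained and the more accessible one and has the required acetal configuration.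

Compound list
1 | methyl (2R)-oxirane-2-carboxylate | COC(=O)[C@H]1CO1 | starting material
2 | allylmagnesium bromide | C=CC[Mg]Br | starting material
3 | methyl (2R)-2-hydroxyhex-5-enoate | COC(=O)[C@H](O)CCC=C | intermediate
4 | methyl methacrylate | C=C(C)C(=O)OC | starting material
5 | dimethyl (2R,5E)-2-hydroxy-6-methylhept-5-enedioate | COC(=O)[C@H](O)CC/C=C(\C)C(=O)OC | intermediate
6 | trifluoromethanesulfonic anhydride | O=S(=O)(OS(=O)(=O)C(F)(F)F)C(F)(F)F | starting material
7 | dimethyl (2R,5E)-6-methyl-2-(trifluoromethanesulfonyloxy)hept-5-enedioate | COC(=O)[C@H](OS(=O)(=O)C(F)(F)F)CC/C=C(\C)C(=O)OC | intermediate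
8 | cyclopent-2-en-1-one | O=C1C=CCC1 | starting material
9 | lithium cyclopenta-1,4-dien-1-olate (cross-conjugated enolate of 8) | [Li+].[O-]C1=CCC=C1 | intermediate
10 | dimethyl (2R,5E)-6-methyl-2-(2-oxocyclopent-3-en-1-yl)hept-5-enedioate | COC(=O)[C@@H](C1CC=CC1=O)CC/C=C(\C)C(=O)OC | intermediate
11 | N-phenylbis(trifluoromethanesulfonimide) | O=S(=O)(N(c1ccccc1)S(=O)(=O)C(F)(F)F)C(F)(F)F | starting material
12 | potassium dienolate of 10 | [K+].COC(=O)[C@@H](C1=C([O-])C=CC1)CC/C=C(\C)C(=O)OC | intermediate
13 | dimethyl (2R,5E)-6-methyl-2-[2-(trifluoromethanesulfonyloxy)cyclopenta-1,3-dien-1-yl]hept-5-enedioate | COC(=O)[C@@H](C1=C(OS(=O)(=O)C(F)(F)F)C=CC1)CC/C=C(\C)C(=O)OC | intermediate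
14 | (tributylstannyl)methanol | CCCC[Sn](CCCC)(CCCC)CO | starting material
15 | dimethyl (2R,5E)-2-[2-(hydroxymethyl)cyclopenta-1,3-dien-1-yl]-6-methylhept-5-enedioate | COC(=O)[C@@H](C1=C(CO)C=CC1)CC/C=C(\C)C(=O)OC | intermediate
16 | methyl (2E)-2-methyl-5-[(4R)-3-oxo-1,3,4,5-tetrahydrocyclopenta[c]pyran-4-yl]pent-2-enoate | O=C1OCC2=C(CC=C2)[C@H]1CC/C=C(\C)C(=O)OC | intermediate
17 | tetracyclic norbornene lactone (Diels–Alder adduct) | COC(=O)[C@]1(C)[C@@H]2C=C3COC(=O)[C@@H]4CC[C@@H]1[C@]34C2 | intermediate
18 | phenyl(tribromomethyl)mercury | BrC(Br)(Br)[Hg]c1ccccc1 | starting material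
19 | exo-dibromocyclopropane adduct of 17 | COC(=O)[C@]1(C)[C@@H]2[C@H]5C(Br)(Br)[C@]53COC(=O)[C@@H]4CC[C@@H]1[C@]34C2 | intermediate
20 | ring-expanded allylic dibromide (exo allylic Br, vinyl Br) | COC(=O)[C@]1(C)[C@@H]2[C@@H](Br)C(Br)=C3COC(=O)[C@@H]4CC[C@@H]1[C@]34C2 | intermediate
21 | 2-bromo-1,3-diene enol lactone | COC(=O)[C@]1(C)[C@@H]2C=C(Br)C3=COC(=O)[C@@H]4CC[C@@H]1[C@]34C2 | intermediate
22 | dienol lactone | COC(=O)[C@]1(C)[C@@H]2C=CC3=COC(=O)[C@@H]4CC[C@@H]1[C@]34C2 | intermediate
23 | lactol (anomer that is acylated is drawn) | COC(=O)[C@]1(C)[C@@H]2C=CC3=CO[C@@H](O)[C@@H]4CC[C@@H]1[C@]34C2 | intermediate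
24 | 3-methylbutanoic anhydride | CC(C)CC(=O)OC(=O)CC(C)C | starting material
25 | CNP0315847.1 (methyl ester, 3-methylbutanoate acetal) | COC(=O)[C@]1(C)[C@@H]2C=CC3=CO[C@@H](OC(=O)CC(C)C)[C@@H]4CC[C@@H]1[C@]34C2 | target

Total step count: 11. Longest linear sequence: 11 steps (1 to 25).

Steps most likely to fail

Step 8. The allyl cation may be captured or rearranged instead of losing HBr cleanly, or the carbene may add sluggishly to the hindered alkene. The fallback is a radical ring expansion that sets out from 17 and comes back at 22. Simmons–Smith cyclopropanation of 17 (Et2Zn, CH2I2, CF3CO2H, CH2Cl2) should give the exo-cyclopropane F1. Wohl–Ziegler bromination (N-bromosuccinimide, AIBN, PhCF3, 80 °C) abstracts a hydrogen from the O–CH2 group next to the cyclopropane. The cyclopropylcarbinyl radical opens the internal bond with ring expansion and is brominated to the homoallylic bromide F2. DBU then eliminates HBr to the conjugated diene 22, so step 9 is no longer needed.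

Step 4. The basic lithium enolate may eliminate triflic acid from 7, exchange protons with loss of optical purity, or alkylate twice. The fallback sets out from 7 and comes back at 10. The soft sodium enolate of tert-butyl 2-oxocyclopentane-1-carboxylate (NaH, THF) displaces the triflate with inversion to give the keto triester F3. CF3CO2H followed by warming removes the tert-butyl ester and CO2 to give the cyclopentanone F4. LiN(i-Pr)2/Me3SiCl at −78 °C gives the less substituted silyl enol ether F5, and Saegusa–Ito oxidation with Pd(OAc)2 in MeCN gives 10.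

Step 11. The free lactol may open to the hydroxy-dienol and tautomerise to an enal before it is acylated, or both anomers may be acylated. The fallback sets out from 23 and comes back at 25. Cl3CCN with catalytic DBU at 0 °C converts the lactol into the anomeric trichloroacetimidate F6. 3-Methylbutanoic acid in CH2Cl2 then substitutes it through the oxocarbenium ion, and the carboxylate should enter from the convex face to give 25.

Further compounds
F1 | step 8 | exo-cyclopropane of 17 | COC(=O)[C@]1(C)[C@@H]2[C@H]5C[C@]53COC(=O)[C@@H]4CC[C@@H]1[C@]34C2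
F2 | step 8 | ring-expanded homoallylic bromide (enol lactone, CHBr next to the bridgehead CH) | COC(=O)[C@]1(C)[C@@H]2C(Br)CC3=COC(=O)[C@@H]4CC[C@@H]1[C@]34C2
F3 | step 4 | tert-butyl 1-[(2R,5E)-1,7-dimethoxy-6-methyl-1,7-dioxohept-5-en-2-yl]-2-oxocyclopentane-1-carboxylate | COC(=O)[C@@H](C1(C(=O)OC(C)(C)C)CCCC1=O)CC/C=C(\C)C(=O)OC
F4 | step 4 | dimethyl (2R,5E)-6-methyl-2-(2-oxocyclopentyl)hept-5-enedioate | COC(=O)[C@@H](C1CCCC1=O)CC/C=C(\C)C(=O)OC
F5 | step 4 | dimethyl (2R,5E)-6-methyl-2-[2-(trimethylsilyloxy)cyclopent-2-en-1-yl]hept-5-enedioate | COC(=O)[C@@H](C1CCC=C1O[Si](C)(C)C)CC/C=C(\C)C(=O)OC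
F6 | step 11 | anomeric trichloroacetimidate of 23 | COC(=O)[C@]1(C)[C@@H]2C=CC3=COC(OC(=N)C(Cl)(Cl)Cl)[C@@H]4CC[C@@H]1[C@]34C2
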